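Atoms carry the numbering of the target throughout: C1–C5 form the five-membered ring, C1 and C5–C10 the seven-membered ring. β is the face of the C1 methyl group, α the opposite face.

## Analysis of the target

Target 27 is a daucane diester built on a trans-fused hydroazulene, in which a cyclopentane (C1–C5) and a cycloheptane (C1, C5–C10) share the C1–C5 bond. It has eight stereocentres: quaternary C1 (β-methyl), C5 (α-H), C2 (β-acetate), C4 (β-hydroxyl, α-isopropyl), C6 (α-anisoate), C8/C9 (α-epoxide, C8 methyl) and C10 (β-hydroxyl). C1 is flanked by three of them (C2, C5, C10) and C5 by two (C4, C6), so the ring-fusion atoms cannot be handled separately from their neighbours. The trisubstituted epoxide next to a free secondary alcohol is acid-labile. Each ester sits 1,3 to a free hydroxyl (C2 acetate and C10–OH across C1, C6 anisoate and C4–OH across C5), which invites acyl migration under base. The difficulty lies in the trans fusion at a quaternary carbon and in telling apart two secondary carbinols, C6 and C10, of similar hindrance: one must be acylated, the other left free next to the epoxide. The strategy rests on one feature: C6 and C10 are both carbinol carbons attached to the fusion atoms and are joined by C7–C8–C9, whose central carbon C8 carries one extra carbon. That is a 2-methylenepropane-1,3-diyl unit spanning two aldehyde carbons.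

## Retrosynthetic reasoning

**27 to 26.** The C8–O and C9–O bonds of the epoxide are cut last, because the epoxide tolerates neither acid nor the base and hydride used earlier. The forward step must deliver oxygen to the α face of the C8=C9 alkene of 26, anti to the axial C1 methyl and to the C10 hydroxyl.

**26 to 25 to 24.** The C10 carbinol is traced to the enone 25, since a C10 ketone is the only reliable device for placing the alkene at C8–C9 and the methyl on C8; 1,2-reduction anti to the C1 methyl then sets C10. The anisoate C–O bond is cut next, giving 24, in which C6–OH is the only acylable hydroxyl. Putting the acetate in before C10–OH exists avoids a late choice between the two neopentyl carbinols at C2 and C10.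

**24 to 23 to 22 to 21.** The conjugated enone 24 comes from the β,γ-unsaturated ketone 23 by double-bond migration. 23 comes from diketone 22 by reduction of the C6 ketone alone, directed by the free C4 hydroxyl. 22 comes from triol 21 by oxidation of both secondary carbinols. This detour is deliberate. It removes any reliance on the carbinol configurations created in the ring-forming step, and it distinguishes C6 from C10 through the one structural difference between them, the neighbouring C4 hydroxyl.

**21 to 16 + 18.** The bonds C6–C7 and C9–C10 are cut together. This removes the seven-membered ring and all its carbon substituents in one operation, and leaves a cyclopentane whose stereocentres can be set by well-understood five-ring chemistry. The forward reaction must join the trans-dialdehyde 16 and the four-carbon dinucleophile 18 by an intermolecular and then an intramolecular allylsilane addition without touching C1 or C5. Cutting elsewhere in the seven-membered ring would leave the C8 branch or one of the carbinols to be introduced separately.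

**18 to 17.** The bis-allylsilane 18 is traced to the dichloride 17 by two C–Si bond formations.

**16 to 14 to 11.** The C6 aldehyde is masked as a vinyl group (14) and the C10 aldehyde as a primary alcohol (11), so that the two carbonyls appear only at the end and the enolisable C5 aldehyde is made last. The acetate (13) and the tertiary silyl ether (14) go on between these operations; the silyl ether protects the β-hydroxy aldehyde against retro-aldol cleavage and dehydration.

**11 to 10 to 9 to 6.** The C4–isopropyl bond is cut at the monocyclic ketone 9. At this stage no ester is present, and the α face of C4 is the open one, anti to the C5 vinyl group. The diol is held as an acetonide (7–10) meanwhile.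

**6 to 5.** The C2 carbinol of 6 is traced to the ketone 5; the neighbouring hydroxymethyl group on the α face delivers hydride and puts the new hydroxyl on the β face.

**5 to 3.** The C5–C6 bond (vinyl) and the C1–C10 bond (hydroxymethyl) are cut together: conjugate addition to 3 anti to the C4 silyloxy group, then trapping of the enolate 4 anti to the new vinyl group. This is the best-controlled way to obtain the trans relation between the two future aldehyde carbons at a quaternary centre. The C4 oxygen of 3 serves first as the controlling stereocentre and later as the site of the ketone.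

**3 to 2 to 1.** The C1 methyl is introduced on the commercially available enantiopure enone 1 by α-iodination to 2 and cross-coupling.

## Alternatives that were turned down

Alternative 1: enzymatic cyclisation. The disconnection cuts C1–C10 and C4–C5 and returns to acyclic farnesyl diphosphate A1. In the forward direction an ionisation-initiated sesquiterpene synthase would fold A1 into daucene A2, with C1 in the required configuration. In its favour, the whole carbon skeleton, the quaternary centre and the C8=C9 alkene arise in one step, which no chemical route can match. Against it, A2 carries no oxygen at all. The target needs oxygen at C2, C4, C6 and C10 and an epoxide; this means C–H oxidation at an unactivated methylene next to C1 (C2), hydration of the tetrasubstituted C4=C5 alkene with the trans fusion set at the same time, and allylic oxidations at C6 and C10 in competition with C7 and the methyl groups. None of these selectivities can be argued from the structure; each would need a dedicated oxidase. Alternative 1 is stronger on skeleton economy. The chosen route offers instead every oxygen installed through carbonyl chemistry with a stated control element.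

Alternative 2: decalin-to-hydroazulene shift. The disconnection cuts C1–C5 and returns to a decalin made from the Wieland–Miescher ketone A3. In the forward direction the all-cis hydroxy mesylate A4 undergoes a semipinacol shift: C1 migrates from the carbinol carbon C6 to the sulfonate carbon C5, contracting one ring and enlarging the other to the hydroazulenone A5. In its favour, A3 is available in quantity, and the migration is stereospecific (retention at C1, inversion at C5), so the trans fusion follows from the mechanism; on this point it is at least as secure as the conjugate-addition control used here, and it avoids a medium-ring closure. Against it, A5 lacks the C2 oxygen, which would have to be placed on an unactivated methylene beside the quaternary carbon. It also lacks the C8 carbon and the C8–C9 unsaturation, which would have to be built stepwise from the C10 carbonyl. A5 holds a C6 ketone α to the fusion hydrogen, so C5 is open to epimerisation for much of the route. The post-rearrangement sequence is therefore longer and less controlled than the six steps that follow ring formation here.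

Alternative 3: late chromium-mediated closure. The disconnection cuts only C9–C10. In the forward direction the seco aldehyde A6, a (Z)-vinyl iodide carrying both esters, would be closed with CrCl2 and catalytic NiCl2 (divalent chromium, divalent nickel) in a Nozaki–Hiyama–Kishi reaction to the allylic alcohol A7, the C4 silyl ether of 26. In its favour, the closure tolerates esters and delivers the C8=C9 alkene and the C10 carbinol together, so only epoxidation and desilylation remain; its endgame is shorter than the one chosen here. Against it, A6 needs a geometrically pure trisubstituted vinyl iodide and a C6 carbinol set on an open chain next to C5, with no cheap correction once the ester is on. The C10 configuration would be fixed in a closure onto a neopentyl aldehyde whose facial preference cannot be predicted, and correcting it by oxidation and reduction would use up the steps saved. The chosen route is weaker in step count after ring formation. It offers in exchange C7–C8–C9 and the methyl carbon from one cheap reagent in one operation, and both carbinols set afterwards under ring control.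

Key step: step 15

Remarks on the chemistry:
- Compound 1 is taken as the commercial enantiopure (R)-enone.
- Compounds 19–21 are drawn as the 6α,10β-carbinols. Epimers at C6 and C10 that form beside them are carried along, since step 16 erases both centres.

## Route

Step 1
Reactants: 1 (R)-4-(tert-butyldimethylsilyloxy)cyclopent-2-en-1-one
Product: 2 (R)-4-(tert-butyldimethylsilyloxy)-2-iodocyclopent-2-en-1-one
Conditions: I2, pyridine/CH2Cl2, 0 °C to rt
Reagents that add atoms: iodine, II
Why: α-Iodination of an enone by conjugate addition of pyridine, iodination of the enolate and loss of pyridine (addition–elimination); the silyl ether and the C4 centre are not involved.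

Step 2
Reactants: 2 (R)-4-(tert-butyldimethylsilyloxy)-2-iodocyclopent-2-en-1-one
Product: 3 (R)-4-(tert-butyldimethylsilyloxy)-2-methylcyclopent-2-en-1-one
Conditions: MeZnCl, Pd(PPh3)4 (5 mol %), THF, 0 °C to rt
Reagents that add atoms: methylzinc chloride, C[Zn]Cl
Why: Negishi cross-coupling of the alkenyl iodide; the organozinc does not add to the enone and the medium is not basic, so the β-silyloxy ketone should not eliminate.

Step 3
Reactants: 3 (R)-4-(tert-butyldimethylsilyloxy)-2-methylcyclopent-2-en-1-one
Product: 5 1α-(hydroxymethyl)-1β-methyl-5β-vinyl-4α-(tert-butyldimethylsilyloxy)cyclopentan-2-one, via bromomagnesium enolate 4 (not isolated)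
Conditions: CH2=CHMgBr, CuBr·SMe2 (10 mol %), THF, −78 °C; then CH2O (gas), −78 to −40 °C; AcOH quench
Reagents that add atoms: vinylmagnesium bromide, C=C[Mg]Br; formaldehyde, C=O
Why: Copper-catalysed conjugate addition places the vinyl group on C5 anti to the C4 silyloxy group; the tetrasubstituted enolate 4 is then hydroxymethylated (aldol) on the face anti to the new vinyl group, which sets the quaternary C1 with CH2OH α and CH3 β. This is the conjugate addition/enolate trapping pattern established for 4-silyloxycyclopentenones.

Step 4
Reactants: 5 1α-(hydroxymethyl)-1β-methyl-5β-vinyl-4α-(tert-butyldimethylsilyloxy)cyclopentan-2-one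
Product: 6 1α-(hydroxymethyl)-1β-methyl-5β-vinyl-4α-(tert-butyldimethylsilyloxy)cyclopentan-2β-ol
Conditions: Me4NBH(OAc)3, MeCN/AcOH (1:1), −30 °C
Reagents that add atoms: none
Why: Hydroxyl-directed Saksena–Evans reduction: the primary hydroxyl binds boron and delivers hydride to the α face of the C2 ketone, so the new hydroxyl is β, trans to CH2OH and cis to the C1 methyl.

Step 5
Reactants: 6 1α-(hydroxymethyl)-1β-methyl-5β-vinyl-4α-(tert-butyldimethylsilyloxy)cyclopentan-2β-ol
Product: 7 acetonide of 6 (isopropylidene bridging O2 and the C10 oxygen; 4α-silyl ether retained)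
Conditions: 2,2-dimethoxypropane, PPTS (cat.), CH2Cl2, rt
Reagents that add atoms: 2,2-dimethoxypropane, COC(C)(C)OC
Why: Acid-catalysed transketalisation closes the six-membered 1,3-dioxane, trans-fused to the cyclopentane, and masks both hydroxyls for the work at C4.

Step 6
Reactants: 7 acetonide silyl ether
Product: 8 acetonide 4α-alcohol
Conditions: TBAF, THF, 0 °C to rt
Reagents that add atoms: none
Why: Fluoride cleavage of the secondary silyl ether; the acetonide and the vinyl group are inert to fluoride.

Step 7
Reactants: 8 acetonide 4α-alcohol
Product: 9 acetonide C4 ketone (5β-vinyl)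
Conditions: Dess–Martin periodinane (DMP), NaHCO3, CH2Cl2, 0 °C to rt
Reagents that add atoms: none
Why: Dess–Martin oxidation under buffered, non-enolising conditions should give the α-vinyl ketone without epimerising C5 or moving the double bond into conjugation; 9 is used at once.

Step 8
Reactants: 9 acetonide C4 ketone
Product: 10 acetonide 4β-hydroxy-4α-isopropyl carbinol
Conditions: iPrMgCl, CeCl3 (anhydrous), THF, −78 °C; AcOH quench
Reagents that add atoms: isopropylmagnesium chloride, CC(C)[Mg]Cl
Why: Organocerium 1,2-addition: the weakly basic cerium reagent adds to the enolisable ketone instead of deprotonating or reducing it. Attack comes from the α face, anti to the adjacent β-vinyl group and the β-methyl at C1, giving 4β-OH and 4α-isopropyl.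

Step 9
Reactants: 10 acetonide 4β-hydroxy-4α-isopropyl carbinol
Product: 11 1α-(hydroxymethyl)-4α-isopropyl-1β-methyl-5β-vinylcyclopentane-2β,4β-diol
Conditions: AcOH/THF/H2O (3:1:1), 40 °C
Reagents that add atoms: none
Why: Aqueous-acid hydrolysis of the trans-fused acetonide; the tertiary alcohol and the vinyl group are stable to dilute acetic acid.

Step 10
Reactants: 11 triol
Product: 12 2β,4β-dihydroxy-4α-isopropyl-1β-methyl-5β-vinylcyclopentane-1α-carbaldehyde
Conditions: TEMPO (10 mol %), PhI(OAc)2, CH2Cl2, rt
Reagents that add atoms: none
Why: Oxoammonium (TEMPO) oxidation is selective for the primary alcohol over the secondary and tertiary ones and stops at the aldehyde. C1 is quaternary, so the aldehyde cannot epimerise, and the trans-disposed C4 hydroxyl cannot form a lactol.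

Step 11
Reactants: 12 dihydroxy aldehyde
Product: 13 2β-acetoxy-4β-hydroxy-4α-isopropyl-1β-methyl-5β-vinylcyclopentane-1α-carbaldehyde
Conditions: Ac2O, pyridine, DMAP (cat.), CH2Cl2, 0 °C
Reagents that add atoms: acetic anhydride, CC(=O)OC(C)=O
Why: DMAP-catalysed acetylation of the only secondary hydroxyl; the hindered tertiary C4 alcohol should not react at 0 °C.

Step 12
Reactants: 13 acetoxy hydroxy aldehyde
Product: 14 2β-acetoxy-4α-isopropyl-1β-methyl-4β-(trimethylsilyloxy)-5β-vinylcyclopentane-1α-carbaldehyde
Conditions: TMSOTf, 2,6-lutidine, CH2Cl2, −78 °C
Reagents that add atoms: trimethylsilyl trifluoromethanesulfonate, C[Si](C)(C)OS(=O)(=O)C(F)(F)F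
Why: Silyl triflate silylation of the hindered tertiary alcohol; the C10 aldehyde has no α-hydrogen and cannot form a silyl enol ether. The ether blocks retro-aldol cleavage and dehydration of the β-oxygenated aldehyde made next.

Step 13
Reactants: 14 silyl ether vinyl aldehyde
Product: 16 trans-dialdehyde (2β-acetoxy-4α-isopropyl-1β-methyl-4β-trimethylsilyloxycyclopentane-1α,5β-dicarbaldehyde), via secondary ozonide 15 (not isolated)
Conditions: O3, CH2Cl2, −78 °C; then PPh3, −78 °C to rt
Reagents that add atoms: ozone, [O-][O+]=O
Why: Ozonolysis of the monosubstituted alkene with reductive cleavage of ozonide 15 gives the C6 aldehyde. The neutral medium should leave C5 (now α to an aldehyde) and the β-silyloxy group untouched; 16 is used without storage.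

Step 14
Reactants: 17 3-chloro-2-(chloromethyl)prop-1-ene
Product: 18 3-(trimethylsilyl)-2-(trimethylsilylmethyl)prop-1-ene
Conditions: Mg turnings, TMSCl, THF, reflux
Reagents that add atoms: chlorotrimethylsilane, C[Si](C)(C)Cl
Why: Barbier-type silylation: each allylic Grignard species is trapped by the chlorosilane as it forms, the usual preparation type for 2-substituted allylsilanes.

Step 15
Reactants: 16 trans-dialdehyde; 18 3-(trimethylsilyl)-2-(trimethylsilylmethyl)prop-1-ene
Product: 21 2β-acetoxy-4α-isopropyl-1β-methyl-8-methylene-trans-hydroazulene-4β,6α,10β-triol, via difluoroboryl mono-adduct 19 (not isolated), via C4-O-trimethylsilyl diol 20 (not isolated)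
Conditions: BF3·OEt2 (2.5 equiv), 2,6-di-tert-butyl-4-methylpyridine (0.2 equiv), CH2Cl2 (0.01 M), −78 °C, slow addition of 18 (1.05 equiv); then 1 M HCl/THF, 0 °C
Reagents that add atoms: none
Why: In this double Hosomi–Sakurai reaction a BF3-bound aldehyde is attacked by the methylene terminus of 18 (SE2′), and loss of the silyl group from the β-silyl cation regenerates an allylsilane in 19. That allylsilane adds to the second BF3-bound aldehyde inside the molecule, forming the other of the two bonds C6–C7 and C9–C10; because the linchpin is symmetrical, the same ring results whichever aldehyde reacts first. The closest known reaction type is the [3+4] annulation of 1,4-dicarbonyl compounds with 2-(silylmethyl)allyl dinucleophiles. The seven-membered ring closes in a 7-exo-trig mode at the carbonyl carbon with the allylsilane π bond inside the forming ring, so both allyl carbons become ring atoms and the methylene stays on C8. C6 arises by Felkin-type addition to the α-branched aldehyde under control of C5, and C10 from a chair-like cyclic transition state with the boron-bound oxygen pseudo-equatorial under control of C1; as C5 lies between two fully substituted carbons the sense at C6 is not secure, and neither centre is needed because step 16 removes both. The step needs ring closure to outrun a second intermolecular allylation (slow addition of 18 at high dilution), retention of the trans fusion (C1 cannot enolise, C5 is not enolised at −78 °C), and no oxygen-bridged product (a five-membered oxocarbenium ion spanning trans substituents of a cyclopentane is disfavoured by the strain of a trans-fused bicyclo[3.3.0] skeleton). The hindered pyridine takes up stray acid that would protodesilylate 18 or 19, and the acidic work-up cleaves the tertiary silyl ether of 20 so that the C4 hydroxyl is free for step 17.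

Step 16
Reactants: 21 triol
Product: 22 2β-acetoxy-4β-hydroxy-4α-isopropyl-1β-methyl-8-methylene-trans-hydroazulene-6,10-dione
Conditions: DMP (3 equiv), NaHCO3, CH2Cl2, 0 °C
Reagents that add atoms: none
Why: Dess–Martin oxidation converts both secondary carbinols, whatever their configuration, into one diketone while the tertiary alcohol is inert. The buffered neutral medium should not isomerise the two β,γ-unsaturated ketones or enolise C5; 22 is carried on crude.

Step 17
Reactants: 22 hydroxy diketone
Product: 23 2β-acetoxy-4β,6α-dihydroxy-4α-isopropyl-1β-methyl-8-methylene-trans-hydroazulen-10-one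
Conditions: Me4NBH(OAc)3, MeCN/AcOH (1:1), −40 to −20 °C
Reagents that add atoms: none
Why: Saksena–Evans reduction: only the C6 ketone is β to the free C4 hydroxyl, which lies on its β face and delivers hydride there, giving the 6α (anti) alcohol. The C10 ketone has no directing hydroxyl and is not reduced by this reagent.

Step 18
Reactants: 23 β,γ-unsaturated hydroxy ketone
Product: 24 2β-acetoxy-4β,6α-dihydroxy-4α-isopropyl-1β,8-dimethyl-trans-hydroazul-8-en-10-one
Conditions: DBU (0.2 equiv), CH2Cl2, rt
Reagents that add atoms: none
Why: Base-catalysed isomerisation through the dienolate (deprotonation at C9, protonation at the exocyclic carbon) gives the conjugated trisubstituted enone, placing the methyl on C8 and the alkene at C8–C9. C1 is quaternary, so the ketone can enolise only toward C9.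

Step 19
Reactants: 24 hydroxy enone
Product: 25 6α-(4-methoxybenzoate) of 24
Conditions: 4-MeOC6H4COCl, DMAP, pyridine, CH2Cl2, 0 °C to rt
Reagents that add atoms: 4-methoxybenzoyl chloride, COc1ccc(cc1)C(Cl)=O
Why: DMAP-catalysed acylation of the only secondary alcohol with retention at C6; the tertiary C4 hydroxyl is not acylated, and the weak base avoids vinylogous elimination of the new ester through the dienolate.

Step 20
Reactants: 25 anisoate enone
Product: 26 10β-allylic alcohol (2β-acetate, 6α-anisoate, 4β-hydroxyl, C8=C9)
Conditions: NaBH4, CeCl3·7H2O, MeOH, −78 °C; AcOH quench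
Reagents that add atoms: none
Why: Luche 1,2-reduction; hydride attacks C10 from the α face, anti to the axial C1 methyl, giving the equatorial 10β-alcohol. Both esters are inert, and the cold acidic quench prevents acetyl migration from O2 to the new alkoxide.

Step 21
Reactants: 26 allylic alcohol
Product: 27 target, the 8α,9α-epoxide
Conditions: dimethyldioxirane (DMDO), acetone, −20 to 0 °C
Reagents that add atoms: dimethyldioxirane, CC1(C)OO1
Why: Dioxirane epoxidation of the electron-rich trisubstituted alkene under neutral conditions. The β face is shielded by the axial C1 methyl, and in acetone the dioxirane shows little hydroxyl direction, so oxygen should arrive on the α face, anti to the C10 hydroxyl; the neutral medium avoids epoxide opening and acyl migration.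

## Compound list

1 | (R)-4-(tert-butyldimethylsilyloxy)cyclopent-2-en-1-one | O=C1C=C[C@H](O[Si](C)(C)C(C)(C)C)C1 | starting material
2 | (R)-4-(tert-butyldimethylsilyloxy)-2-iodocyclopent-2-en-1-one | O=C1C(I)=C[C@H](O[Si](C)(C)C(C)(C)C)C1 | intermediate
3 | (R)-4-(tert-butyldimethylsilyloxy)-2-methylcyclopent-2-en-1-one | O=C1C(C)=C[C@H](O[Si](C)(C)C(C)(C)C)C1 | intermediate
4 | bromomagnesium enolate (O–Mg on C2, C1=C2; 5β-vinyl, 4α-silyloxy) | C=C[C@H]1[C@H](O[Si](C)(C)C(C)(C)C)CC(O[Mg]Br)=C1C | intermediate
5 | 1α-(hydroxymethyl)-1β-methyl-5β-vinyl-4α-(tert-butyldimethylsilyloxy)cyclopentan-2-one | C=C[C@H]1[C@H](O[Si](C)(C)C(C)(C)C)CC(=O)[C@]1(C)CO | intermediate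
6 | 1α-(hydroxymethyl)-1β-methyl-5β-vinyl-4α-(tert-butyldimethylsilyloxy)cyclopentan-2β-ol | C=C[C@H]1[C@H](O[Si](C)(C)C(C)(C)C)C[C@@H](O)[C@]1(C)CO | intermediate
7 | acetonide of 6 (isopropylidene on O2 and the C10 oxygen) | C=C[C@H]1[C@H](O[Si](C)(C)C(C)(C)C)C[C@@H](OC(C)(C)OC2)[C@@]12C | intermediate
8 | acetonide 4α-alcohol | C=C[C@H]1[C@H](O)C[C@@H](OC(C)(C)OC2)[C@@]12C | intermediate
9 | acetonide C4 ketone | C=C[C@H]1C(=O)C[C@@H](OC(C)(C)OC2)[C@@]12C | intermediate
10 | acetonide 4β-hydroxy-4α-isopropyl carbinol | C=C[C@H]1[C@](O)(C(C)C)C[C@@H](OC(C)(C)OC2)[C@@]12C | intermediate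
11 | 1α-(hydroxymethyl)-4α-isopropyl-1β-methyl-5β-vinylcyclopentane-2β,4β-diol | C=C[C@H]1[C@](O)(C(C)C)C[C@@H](O)[C@]1(C)CO | intermediate
12 | 2β,4β-dihydroxy-4α-isopropyl-1β-methyl-5β-vinylcyclopentane-1α-carbaldehyde | C=C[C@H]1[C@](O)(C(C)C)C[C@@H](O)[C@]1(C)C=O | intermediate
13 | 2β-acetoxy-4β-hydroxy-4α-isopropyl-1β-methyl-5β-vinylcyclopentane-1α-carbaldehyde | C=C[C@H]1[C@](O)(C(C)C)C[C@@H](OC(C)=O)[C@]1(C)C=O | intermediate
14 | 2β-acetoxy-4α-isopropyl-1β-methyl-4β-(trimethylsilyloxy)-5β-vinylcyclopentane-1α-carbaldehyde | C=C[C@H]1[C@](O[Si](C)(C)C)(C(C)C)C[C@@H](OC(C)=O)[C@]1(C)C=O | intermediate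
15 | secondary ozonide (1,2,4-trioxolane) of 14 | O1OCOC1[C@H]2[C@](O[Si](C)(C)C)(C(C)C)C[C@@H](OC(C)=O)[C@]2(C)C=O | intermediate
16 | 2β-acetoxy-4α-isopropyl-1β-methyl-4β-(trimethylsilyloxy)cyclopentane-1α,5β-dicarbaldehyde (trans-dialdehyde) | O=C[C@H]1[C@](O[Si](C)(C)C)(C(C)C)C[C@@H](OC(C)=O)[C@]1(C)C=O | intermediate
17 | 3-chloro-2-(chloromethyl)prop-1-ene | C=C(CCl)CCl | starting material
18 | 3-(trimethylsilyl)-2-(trimethylsilylmethyl)prop-1-ene | C=C(C[Si](C)(C)C)C[Si](C)(C)C | intermediate
19 | mono-adduct: C6 difluoroboryl alkoxide bearing the 2-(trimethylsilylmethyl)allyl chain, C10 aldehyde intact | C[Si](C)(C)CC(=C)C[C@H](OB(F)F)[C@H]1[C@](O[Si](C)(C)C)(C(C)C)C[C@@H](OC(C)=O)[C@]1(C)C=O | intermediate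
20 | C4-O-trimethylsilyl ether of 21 | O[C@H]1CC(=C)C[C@H](O)[C@]2(C)[C@@H]1[C@](O[Si](C)(C)C)(C(C)C)C[C@H]2OC(C)=O | intermediate
21 | 2β-acetoxy-4α-isopropyl-1β-methyl-8-methylene-trans-hydroazulene-4β,6α,10β-triol (5α-H) | O[C@H]1CC(=C)C[C@H](O)[C@]2(C)[C@@H]1[C@](O)(C(C)C)C[C@H]2OC(C)=O | intermediate
22 | 2β-acetoxy-4β-hydroxy-4α-isopropyl-1β-methyl-8-methylene-trans-hydroazulene-6,10-dione | O=C1CC(=C)CC(=O)[C@]2(C)[C@@H]1[C@](O)(C(C)C)C[C@H]2OC(C)=O | intermediate
23 | 2β-acetoxy-4β,6α-dihydroxy-4α-isopropyl-1β-methyl-8-methylene-trans-hydroazulen-10-one | O[C@H]1CC(=C)CC(=O)[C@]2(C)[C@@H]1[C@](O)(C(C)C)C[C@H]2OC(C)=O | intermediate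
24 | 2β-acetoxy-4β,6α-dihydroxy-4α-isopropyl-1β,8-dimethyl-trans-hydroazul-8-en-10-one | O[C@H]1CC(C)=CC(=O)[C@]2(C)[C@@H]1[C@](O)(C(C)C)C[C@H]2OC(C)=O | intermediate
25 | 6α-(4-methoxybenzoate) of 24 | COc1ccc(C(=O)O[C@H]2CC(C)=CC(=O)[C@]3(C)[C@@H]2[C@](O)(C(C)C)C[C@H]3OC(C)=O)cc1 | intermediate
26 | 10β-allylic alcohol from 25 | COc1ccc(C(=O)O[C@H]2CC(C)=C[C@H](O)[C@]3(C)[C@@H]2[C@](O)(C(C)C)C[C@H]3OC(C)=O)cc1 | intermediate
27 | CNP0371526.1: 2β-acetoxy-8α,9α-epoxy-4β,10β-dihydroxy-6α-(4-methoxybenzoyloxy)daucane | COc1ccc(C(=O)O[C@H]2C[C@@]3(C)O[C@H]3[C@H](O)[C@]3(C)[C@@H]2[C@](O)(C(C)C)C[C@H]3OC(C)=O)cc1 | target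

## Step count and least certain steps

Total: 21 steps. Longest linear sequence: 20 steps (steps 1–13 and 15–21, from 1); step 14 is the one-step side branch to 18.

**Step 15 (key step).** The likeliest failure is that closure onto the neopentyl C10 aldehyde is outrun by a second intermolecular allylation or by protodesilylation of the regenerated allylsilane, so that open-chain products form. Lewis-acid-induced loss of the tertiary silyloxy group is the second concern. The fallback replaces electrophile activation by a nucleophilic allylmetal under neutral conditions. It sets out from 16 and the dichloride 17: indium powder and NaI in DMF at high dilution should add an allylindium species to one aldehyde, giving the chloride mono-adduct F1; its allylic chloride is then metalated in turn and adds to the remaining aldehyde inside the molecule. This gives 20, which the dilute-acid treatment of step 15 converts to 21, where the route is rejoined.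

**Step 3.** The likeliest failure is incomplete trapping of the hindered tetrasubstituted enolate: proton transfer to the C3 side followed by β-elimination of the silyloxy group, or capture by oligomeric formaldehyde. The fallback sets out from 3. Conjugate addition of the vinyl Grignard reagent with CuBr·SMe2 in the presence of TMSCl gives the isolable trimethylsilyl enol ether F2. A Mukaiyama aldol reaction with aqueous formaldehyde and catalytic Yb(OTf)3 in THF then gives 5, where the route is rejoined.

**Step 16.** The likeliest failures are migration of the exocyclic double bond into conjugation with the C6 ketone, loss of the trans fusion by enolisation at C5, and retro-aldol opening of the C4–C5 bond in the tertiary β-hydroxy ketone. In addition, step 17 depends on a hindered tertiary hydroxyl exchanging onto boron. The fallback never makes the C6 ketone. It sets out from 21: 2,2-dimethoxypropane and PPTS tie O4 and O6 together as the O4,O6-acetonide F3; Dess–Martin oxidation of the remaining C10 carbinol then gives the keto acetonide F4; DBU moves the double bond to give the enone acetonide F5; aqueous acetic acid finally releases 24, where the route is rejoined. This fallback keeps the C6 configuration delivered by step 15. Should step 15 deliver the 6β-epimeric triol F6 instead, the same four operations would lead through its acetonide F7, the 6β keto acetonide F8 and the 6β enone acetonide F9 to the 6-epi-hydroxy enone F10; a Mitsunobu esterification with 4-methoxybenzoic acid, PPh3 and diisopropyl azodicarboxylate would then invert C6 and give 25, where the route is rejoined.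

**Step 21.** The likeliest failure is poor facial selectivity, through residual direction by the C10 hydroxyl toward the β face; oxidation of the allylic alcohol is a lesser risk. The fallback removes the directing hydroxyl. It sets out from 26: TESCl and imidazole give the C10 triethylsilyl ether F11; mCPBA with NaHCO3 then epoxidises anti to both the silyloxy group and the C1 methyl, giving the silylated α-epoxide F12; TBAF buffered with AcOH gives 27, where the route is rejoined.

## Further compounds

F1 | step 15 | chloride mono-adduct: C6 carbinol bearing the 2-(chloromethyl)allyl chain, C10 aldehyde intact | ClCC(=C)C[C@H](O)[C@H]1[C@](O[Si](C)(C)C)(C(C)C)C[C@@H](OC(C)=O)[C@]1(C)C=O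
F2 | step 3 | trimethylsilyl enol ether of the 5β-vinyl-4α-silyloxy ketone | C=C[C@H]1[C@H](O[Si](C)(C)C(C)(C)C)CC(O[Si](C)(C)C)=C1C
F3 | step 16 | O4,O6-acetonide of 21 | CC1(C)O[C@H]2CC(=C)C[C@H](O)[C@]3(C)[C@@H]2[C@](O1)(C(C)C)C[C@H]3OC(C)=O
F4 | step 16 | O4,O6-acetonide C10 ketone | CC1(C)O[C@H]2CC(=C)CC(=O)[C@]3(C)[C@@H]2[C@](O1)(C(C)C)C[C@H]3OC(C)=O
F5 | step 16 | O4,O6-acetonide of enone 24 | CC1(C)O[C@H]2CC(C)=CC(=O)[C@]3(C)[C@@H]2[C@](O1)(C(C)C)C[C@H]3OC(C)=O
F6 | step 16 | 6β-epimer of triol 21 | O[C@@H]1CC(=C)C[C@H](O)[C@]2(C)[C@@H]1[C@](O)(C(C)C)C[C@H]2OC(C)=O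
F7 | step 16 | O4,O6-acetonide of the 6β-epimeric triol | CC1(C)O[C@@H]2CC(=C)C[C@H](O)[C@]3(C)[C@@H]2[C@](O1)(C(C)C)C[C@H]3OC(C)=O
F8 | step 16 | 6β O4,O6-acetonide C10 ketone | CC1(C)O[C@@H]2CC(=C)CC(=O)[C@]3(C)[C@@H]2[C@](O1)(C(C)C)C[C@H]3OC(C)=O
F9 | step 16 | 6β O4,O6-acetonide enone | CC1(C)O[C@@H]2CC(C)=CC(=O)[C@]3(C)[C@@H]2[C@](O1)(C(C)C)C[C@H]3OC(C)=O
F10 | step 16 | 6-epi-hydroxy enone (6β-epimer of 24) | O[C@@H]1CC(C)=CC(=O)[C@]2(C)[C@@H]1[C@](O)(C(C)C)C[C@H]2OC(C)=O
F11 | step 21 | C10 triethylsilyl ether of 26 | COc1ccc(C(=O)O[C@H]2CC(C)=C[C@H](O[Si](CC)(CC)CC)[C@]3(C)[C@@H]2[C@](O)(C(C)C)C[C@H]3OC(C)=O)cc1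
F12 | step 21 | C10 triethylsilyl ether of 27 | COc1ccc(C(=O)O[C@H]2C[C@@]3(C)O[C@H]3[C@H](O[Si](CC)(CC)CC)[C@]3(C)[C@@H]2[C@](O)(C(C)C)C[C@H]3OC(C)=O)cc1
A1 | alternative 1 | (2E,6E)-farnesyl diphosphate | CC(C)=CCC/C(C)=C/CC/C(C)=C/COP(O)(=O)OP(O)(O)=O
A2 | alternative 1 | daucene (dauca-4,8-diene) | CC1=CC[C@@]2(C)CCC(C(C)C)=C2CC1
A3 | alternative 2 | (S)-Wieland–Miescher ketone | C[C@]12CCC(=O)C=C1CCCC2=O
A4 | alternative 2 | all-cis decalin hydroxy mesylate (C6 tertiary carbinol, C5 mesylate, C4 silyl ether, C10 dioxolane) | CS(=O)(=O)O[C@H]1[C@@H](O[Si](C)(C)C(C)(C)C)CC[C@]2(C)C3(OCCO3)CCC[C@]12O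
A5 | alternative 2 | trans-fused hydroazulen-6-one (C4 silyl ether, C10 dioxolane) | O=C1CCCC2(OCCO2)[C@]3(C)[C@@H]1[C@@H](O[Si](C)(C)C(C)(C)C)CC3
A6 | alternative 3 | seco (Z)-vinyl iodide aldehyde carrying both esters and the C4 triethylsilyl ether | COc1ccc(C(=O)O[C@@H](C/C(C)=C\I)[C@H]1[C@](O[Si](CC)(CC)CC)(C(C)C)C[C@@H](OC(C)=O)[C@]1(C)C=O)cc1
A7 | alternative 3 | C4 triethylsilyl ether of 26 | COc1ccc(C(=O)O[C@H]2CC(C)=C[C@H](O)[C@]3(C)[C@@H]2[C@](O[Si](CC)(CC)CC)(C(C)C)C[C@H]3OC(C)=O)cc1
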